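(The readings were generated by integration with made-up constants, and the scatter is random.)

I began with an easy step: I treated the substrate as a first-order decay with one time constant, as if the reagent in the reaction phase held steady (pseudo-first-order), with that time constant shortened in proportion to the reagent charged.

common to all: substrate 0.20 M
- north: reagent in the second phase 1.2 equiv; run made earlier
- west: reagent in the second phase 1.9 equiv; run made earlier
- flask: reagent in the second phase 2.50 equiv; time 15 h; volume of the second phase over the first 0.25

- north (time / h: target / %): 2.50: 6.9; 5.00: 13.9; 6.00: 15.0; 10.0: 21.0
- west (time / h: target / %): 2.50: 9.7; 5.00: 18.7; 6.00: 23.7; 10.0: 30.3

(standard deviation of a reading: 1 percentage point)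

- autumn: doubling the transfer coefficient of the reagent in the second phase, all else as stated
- dusk: doubling the amount of reagent in the second phase, all else as stated

- how much target there is at 15 h, in percent of the substrate charged
- the change that raises the amount of target at 15 h, in percent of the substrate charged most ("none" if none brings more than 2 percentage points) (autumn / dusk / none)
- amount of target at 15 h, in percent of the substrate charged, after dusk

- in the second phase: reagent in the second phase; everything else is in the first
- charges count per volume of the first phase; a concentration in a rate is the amount of a species over the volume of its own phase; every rate counts per litre of the first phase
- the numbers in the tables scatter by 1 percentage point (one standard deviation)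
- steps that have been proposed: reagent in the reaction phase <-> reagent in the second phase; substrate + reagent in the reaction phase -> target; reagent in the reaction phase + target -> over-reacted product; reagent in the reaction phase -> decomposed reagent; target <-> isomer of the product
- the earlier runs hold the two phases in the same ratio of volumes as the flask asked about

Scaling the last west reading, 30.3% at 10.0 h, by equivalents and by time gave 0.712 for the flask as its turnover count, the number of substrate time constants elapsed. The north run, scaled the same way, gave 0.737. Taking target for all the substrate spent, I expected 51.0% of target in the flask. Doubling my count for dusk gave me 75.9%. My count held no transfer term, and the two runs agreed without one, so I expected little from autumn.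

The forecast, “Allowing for sublinearity and hidden losses”, stood lower than my figures: 46% of target, dusk as the best change, and 68% after it.

The flask gave 41.5% of target. Dusk added 13 percentage points and reached 54.9%, while autumn added 0.27 points.

    reagent in the reaction phase ⇌ reagent in the second phase, rate k1*([reagent in the reaction phase] - [reagent in the second phase]/K1) per volume of the first phase (partition coefficient = 0.660, kL = 3.10 × 10⁻⁵ s⁻¹)
    substrate + reagent in the reaction phase → target (k = 6.80 × 10⁻⁵ M⁻¹ s⁻¹)
    reagent in the reaction phase + target → over-reacted product (k = 7.70 × 10⁻⁶ M⁻¹ s⁻¹)
    reagent in the reaction phase → decomposed reagent (k = 1.70 × 10⁻⁵ s⁻¹)
    target ⇌ isomer of the product (K = 3.60, k = 8.80 × 10⁻⁶ s⁻¹)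

My count tallied substrate that had reacted, and target is one part of that. At 15.0 h the flask had 43.0% of its substrate left, so 57.0% had reacted against my 51.0%, and 12.9% stood as isomer of the product. The neighbouring flask held 0.12 M of substrate at the same equivalents, so its reagent charge per volume of the first phase fell in step and my count for it became 0.427, or 34.8% of its substrate reacted. That flask left 58.4% of its substrate, with 9.12% as isomer of the product and 31.3% as target.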